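**Plan** (ring numbered C1 = carbonyl, C2 = alkenyl carbon, C3 = CH2OH carbon, C4 and C5 = carbinols, C6 = carbon bearing the butenoic acid chain)
1. Cuts, in retrosynthetic order: the C2–alkenyl bond (Stille coupling on a 2-iodoenone); the C2=C3 enone with C4–OH and C5–OH back to an exo-epoxy 7-oxanorbornanone (reductive bridge opening); the C6–CH2 bond (enolate alkylation); last, C1–C2 and C5–C6 together (Diels–Alder).
2. Enabling feature: C2–C3–C4–C5 with the C5 oxygen is a latent 3-(hydroxymethyl)furan and C1–C6 a latent two-carbon β-keto ester unit (a 3-bromopropiolate). The C4-OH, C5-OH and C6 chain are all cis, so all three lie on the oxygen-bridge (exo) face of a 7-oxabicyclo[2.2.1]heptene.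
3. Forward: furan + bromoynoate gives the carbocycle inside an oxanorbornadiene; bromide is exchanged for a chiral amine and the ester carbon leaves as CO2 to give the ketone; exo-alkylation, exo-epoxidation, then SmI2 cuts the oxygen bridge and opens the epoxide to the enone cis-diol; acetonide, iodination, Stille coupling, global acidolysis.
4. Stereochemistry: the bridgeheads are resolved as (R)-1-phenylethylamine enamines (bought stereocentre); C6 and C4 are relayed from them by exo attack and the C5 oxygen is the furan oxygen; the remote carbinol comes from (R)-propylene oxide; alkene geometries come from Wittig olefination and syn-hydrostannation.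

Key step: step 4

Remark: compounds 12 and 23 are taken as purchasable, and the two diastereomeric enamino esters of step 5 are assumed to be separable on silica or by crystallisation (TBS = tert-butyldimethylsilyl).

**Step 1**
Reactants: 1 furan-3-ylmethanol
Product: 2 tert-butyl(furan-3-ylmethoxy)dimethylsilane
Conditions: TBSCl, imidazole, CH2Cl2, 0 °C to rt
Reagents that add atoms: tert-butyldimethylsilyl chloride, CC(C)(C)[Si](C)(C)Cl
Why: Imidazole-promoted silylation of the primary alcohol masks the hydroxyl, which would otherwise add to the bromoynoate, and leaves an electron-releasing CH2OSi group on C3 of the furan.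

**Step 2**
Reactants: 3 propiolic acid; 4 allyl alcohol
Product: 5 allyl propiolate (prop-2-en-1-yl prop-2-ynoate)
Conditions: TsOH·H2O (cat.), PhH, reflux, Dean–Stark
Reagents that add atoms: none
Why: Fischer esterification driven by azeotropic removal of water; the allyl ester is chosen because zerovalent palladium can remove it later under neutral conditions.

**Step 3**
Reactants: 5 allyl propiolate
Product: 6 allyl 3-bromopropiolate (prop-2-en-1-yl 3-bromoprop-2-ynoate)
Conditions: NBS, AgNO3 (cat.), acetone, rt
Reagents that add atoms: N-bromosuccinimide, O=C1CCC(=O)N1Br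
Why: Silver-catalysed electrophilic bromination of the terminal alkyne (through the silver acetylide) gives the 1-bromoalkyne, which is used fresh.

**Step 4**
Reactants: 2 tert-butyl(furan-3-ylmethoxy)dimethylsilane; 6 allyl 3-bromopropiolate
Product: 7 racemic prop-2-en-1-yl (1R*,4S*)-3-bromo-5-{[(TBS)oxy]methyl}-7-oxabicyclo[2.2.1]hepta-2,5-diene-2-carboxylate
Conditions: PhMe, 80 °C, BHT (cat.), sealed tube
Reagents that add atoms: none
Why: Thermal, concerted but asynchronous [4+2] cycloaddition in which the furan of 2 is the 4π partner (its α-carbons become C2 and C5 of the target ring and its oxygen the C5 hydroxyl oxygen) and the bromoynoate 6 the 2π partner (future C1, marked by bromine, and C6, carrying the ester). The closest known reaction type is the thermal Diels–Alder addition of alkyl 3-bromopropiolates to furans, which gives 3-bromo-7-oxanorbornadiene-2-carboxylates. The six-membered carbocycle closes by intermolecular suprafacial/suprafacial [4+2] addition, and the 7-oxabicyclo[2.2.1]heptadiene forms with it. The two bridgeheads are the only new stereocentres: the one-atom oxygen bridge fixes their relative configuration, they form as a racemate, and the absolute sense is selected in step 5. The step needs regioselectivity only (an alkyne has no endo/exo question): the electron-releasing CH2OTBS group on C3 of the furan makes the adjacent α-carbon the more nucleophilic terminus (para rule for 2-substituted dienes), which should pair with the bromine-bearing β-carbon of the ynoate where the LUMO coefficient is largest, and the bulky silyl ether keeps the larger ester end on the far side. This directing effect is modest, so some of the other regioisomer is expected and should be removable by chromatography at this stage.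

**Step 5**
Reactants: 7 racemic bromo-oxanorbornadiene allyl ester
Product: 8 prop-2-en-1-yl (1R,4S)-5-{[(TBS)oxy]methyl}-3-{[(1R)-1-phenylethyl]amino}-7-oxabicyclo[2.2.1]hepta-2,5-diene-2-carboxylate
Conditions: (R)-1-phenylethylamine, Et3N, MeCN, 0 °C to rt; diastereomers separated on silica
Reagents that add atoms: (R)-1-phenylethylamine, C[C@@H](N)c1ccccc1
Why: Addition–elimination (vinylic substitution) of the amine at the bromine-bearing β-carbon of the strained enoate gives the hydrogen-bonded enamino ester, and the bought (R) stereocentre turns the two bridgehead enantiomers into diastereomers, of which the (1R,4S) one is kept.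

**Step 6**
Reactants: 8 (1R,4S) enamino allyl ester
Product: 11 (1S,4S)-6-{[(TBS)oxy]methyl}-7-oxabicyclo[2.2.1]hept-5-en-2-one, via enamino acid 9 (not isolated), via imine 10 (not isolated)
Conditions: Pd(PPh3)4 (cat.), morpholine, THF, rt; then aq. oxalic acid, rt
Reagents that add atoms: water, O
Why: Palladium-catalysed deallylation (allyl transfer from the π-allyl complex of zerovalent palladium to morpholine) frees the vinylogous carbamic acid, which loses CO2 on acidification like a β-keto acid, and the resulting imine is hydrolysed, so the ester carbon that steered the cycloaddition leaves without base and the bridgeheads are untouched.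

**Step 7**
Reactants: 12 tert-butyl 2-(triphenyl-λ5-phosphanylidene)propanoate; 13 glycolaldehyde dimer (1,4-dioxane-2,5-diol)
Product: 14 tert-butyl (2E)-4-hydroxy-2-methylbut-2-enoate
Conditions: CH2Cl2, reflux
Reagents that add atoms: none
Why: Wittig olefination of the aldehyde (released from its dimer) with a stabilised ylide gives the E-trisubstituted enoate under thermodynamic control of the oxaphosphetane.

**Step 8**
Reactants: 14 tert-butyl (2E)-4-hydroxy-2-methylbut-2-enoate
Product: 15 tert-butyl (2E)-4-bromo-2-methylbut-2-enoate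
Conditions: CBr4, PPh3, CH2Cl2, 0 °C
Reagents that add atoms: carbon tetrabromide, BrC(Br)(Br)Br
Why: Appel bromination of the primary allylic alcohol proceeds by SN2 at CH2 and keeps the alkene geometry.

**Step 9**
Reactants: 11 (1S,4S) oxanorbornenone; 15 tert-butyl (2E)-4-bromo-2-methylbut-2-enoate
Product: 17 (1S,3R,4R)-3-exo-[(2E)-4-tert-butoxy-3-methyl-4-oxobut-2-en-1-yl]-6-{[(TBS)oxy]methyl}-7-oxabicyclo[2.2.1]hept-5-en-2-one, via lithium enolate 16 (not isolated)
Conditions: LiN(i-Pr)2 (LDA), THF, −78 °C; then 15, DMPU, −78 to −40 °C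
Reagents that add atoms: none
Why: Enolate alkylation (SN2): only C3 of the bicycle can enolise (the bridgehead cannot, Bredt's rule), and the enolate is attacked by the allylic bromide on the exo face, syn to the oxygen bridge, which sets C6 of the target cis to the future C5 oxygen.

**Step 10**
Reactants: 17 exo-alkylated oxanorbornenone
Product: 18 exo-5,6-epoxide of 17 (epoxide oxygen syn to the oxygen bridge; CH2OTBS on the epoxide carbon next to the C1 bridgehead)
Conditions: DMDO, acetone, 0 °C
Reagents that add atoms: dimethyldioxirane, CC1(C)OO1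
Why: Electrophilic epoxidation of the strained, electron-rich trisubstituted alkene from the exo face places the future C4 oxygen on the bridge side; the electron-poor enoate is left alone and the neutral dioxirane avoids Baeyer–Villiger oxidation of the ketone.

**Step 11**
Reactants: 18 exo-epoxy oxanorbornanone
Product: 20 tert-butyl (2E)-4-[(1R,5R,6S)-4-{[(TBS)oxy]methyl}-5,6-dihydroxy-2-oxocyclohex-3-en-1-yl]-2-methylbut-2-enoate, via epoxy ketol 19 (not isolated)
Conditions: SmI2, THF/MeOH, −78 °C; then Et3N, 0 °C
Reagents that add atoms: none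
Why: SmI2 reduces the ketone to a ketyl that expels the α-oxygen bridge (the known reductive opening of 7-oxanorbornan-2-ones), and the enolisable β,γ-epoxy ketone then opens by E1cB to the γ-hydroxy enone; no stereocentre is touched, so C4-OH, C5-OH and the C6 chain stay cis.

**Step 12**
Reactants: 20 enone cis-diol
Product: 21 4,5-O-isopropylidene derivative of 20 (cis-fused acetonide)
Conditions: Me2C(OMe)2, PPTS (cat.), CH2Cl2, rt
Reagents that add atoms: 2,2-dimethoxypropane, COC(C)(C)OC
Why: Acid-catalysed transketalisation on the cis-1,2-diol protects the β-hydroxy ketone against elimination during the next two steps.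

**Step 13**
Reactants: 21 acetonide enone
Product: 22 2-iodo derivative of 21 (iodine on the enone α-carbon, target C2)
Conditions: I2, pyridine, DMAP (cat.), CH2Cl2, rt
Reagents that add atoms: iodine, II
Why: Baylis–Hillman-type α-iodination (conjugate addition of the amine, iodination of the enolate, elimination), as known for 3-substituted cyclohexenones and for 4,5-O-isopropylidene cyclohexenones.

**Step 14**
Reactants: 23 (4-bromobut-1-yn-1-yl)trimethylsilane; 24 (R)-2-methyloxirane
Product: 26 (2R)-7-(trimethylsilyl)hept-6-yn-2-ol, via Grignard reagent 25 (not isolated)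
Conditions: Mg, THF, rt; then CuI (cat.), 24, THF, −30 to 0 °C; aq. NH4Cl
Reagents that add atoms: none
Why: Copper-catalysed Grignard opening of the epoxide at its unsubstituted carbon (SN2) leaves the bought stereocentre untouched and gives the (R) alcohol.

**Step 15**
Reactants: 26 (2R)-7-(trimethylsilyl)hept-6-yn-2-ol
Product: 27 (2R)-hept-6-yn-2-ol
Conditions: K2CO3, MeOH, rt
Reagents that add atoms: none
Why: Methoxide-mediated protodesilylation of the alkynylsilane frees the terminal alkyne.

**Step 16**
Reactants: 27 (2R)-hept-6-yn-2-ol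
Product: 28 (2R,6E)-7-(tributylstannyl)hept-6-en-2-ol
Conditions: Bu3SnH, Pd2(dba)3 (cat.), Cy3P·HBF4 (cat.), i-Pr2NEt, CH2Cl2, 0 °C
Reagents that add atoms: tributyltin hydride, CCCC[SnH](CCCC)CCCC
Why: Palladium-catalysed hydrostannation is a syn addition, and the bulky trialkylphosphine directs tin to the terminal carbon, giving the E-vinylstannane.

**Step 17**
Reactants: 22 iodoenone; 28 (2R,6E)-7-(tributylstannyl)hept-6-en-2-ol
Product: 29 2-[(1E,6R)-6-hydroxyhept-1-en-1-yl] derivative of 21 (fully protected target: tert-butyl ester, TBS ether, acetonide)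
Conditions: Pd2(dba)3 (cat.), AsPh3, CuI (cat.), NMP, rt to 40 °C
Reagents that add atoms: none
Why: Stille coupling of the 2-iodoenone with the E-vinylstannane under neutral conditions forms the C2–alkenyl bond with retention of both alkene geometries and tolerates the free secondary alcohol.

**Step 18**
Reactants: 29 fully protected target
Product: 30 pestallic acid I
Conditions: TFA/CH2Cl2 (1:1), H2O (5 equiv), 0 °C to rt
Reagents that add atoms: none
Why: Acidolysis removes the tert-butyl ester (through the tert-butyl cation), the acetonide and the silyl ether in one operation without base, which the β-hydroxy ketone and the C6 stereocentre would not tolerate.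

**Compound list**
1 | furan-3-ylmethanol | OCc1ccoc1 | starting material
2 | tert-butyl(furan-3-ylmethoxy)dimethylsilane | CC(C)(C)[Si](C)(C)OCc1ccoc1 | intermediate
3 | propiolic acid | C#CC(=O)O | starting material
4 | allyl alcohol | C=CCO | starting material
5 | allyl propiolate | C#CC(=O)OCC=C | intermediate
6 | allyl 3-bromopropiolate | BrC#CC(=O)OCC=C | intermediate
7 | racemic prop-2-en-1-yl (1R*,4S*)-3-bromo-5-{[(TBS)oxy]methyl}-7-oxabicyclo[2.2.1]hepta-2,5-diene-2-carboxylate | C=CCOC(=O)C1=C(Br)C2OC1C=C2CO[Si](C)(C)C(C)(C)C | intermediate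
8 | prop-2-en-1-yl (1R,4S)-5-{[(TBS)oxy]methyl}-3-{[(1R)-1-phenylethyl]amino}-7-oxabicyclo[2.2.1]hepta-2,5-diene-2-carboxylate | C=CCOC(=O)C1=C(N[C@H](C)c3ccccc3)[C@H]2O[C@@H]1C=C2CO[Si](C)(C)C(C)(C)C | intermediate
9 | (1R,4S)-5-{[(TBS)oxy]methyl}-3-{[(1R)-1-phenylethyl]amino}-7-oxabicyclo[2.2.1]hepta-2,5-diene-2-carboxylic acid | OC(=O)C1=C(N[C@H](C)c3ccccc3)[C@H]2O[C@@H]1C=C2CO[Si](C)(C)C(C)(C)C | intermediate
10 | (1S,4S)-6-{[(TBS)oxy]methyl}-N-[(1R)-1-phenylethyl]-7-oxabicyclo[2.2.1]hept-5-en-2-imine | C[C@@H](N=C1C[C@H]2C=C(CO[Si](C)(C)C(C)(C)C)[C@@H]1O2)c1ccccc1 | intermediate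
11 | (1S,4S)-6-{[(TBS)oxy]methyl}-7-oxabicyclo[2.2.1]hept-5-en-2-one | O=C1C[C@H]2C=C(CO[Si](C)(C)C(C)(C)C)[C@@H]1O2 | intermediate
12 | tert-butyl 2-(triphenyl-λ5-phosphanylidene)propanoate | CC(=P(c1ccccc1)(c1ccccc1)c1ccccc1)C(=O)OC(C)(C)C | starting material
13 | glycolaldehyde dimer (1,4-dioxane-2,5-diol) | OC1COC(O)CO1 | starting material
14 | tert-butyl (2E)-4-hydroxy-2-methylbut-2-enoate | C/C(=C\CO)C(=O)OC(C)(C)C | intermediate
15 | tert-butyl (2E)-4-bromo-2-methylbut-2-enoate | C/C(=C\CBr)C(=O)OC(C)(C)C | intermediate
16 | lithium enolate of 11 (C2=C3 enolate, bridgeheads as in 11) | [Li]OC1=C[C@H]2C=C(CO[Si](C)(C)C(C)(C)C)[C@@H]1O2 | intermediate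
17 | (1S,3R,4R)-3-exo-[(2E)-4-tert-butoxy-3-methyl-4-oxobut-2-en-1-yl]-6-{[(TBS)oxy]methyl}-7-oxabicyclo[2.2.1]hept-5-en-2-one | O=C1[C@H](C/C=C(\C)C(=O)OC(C)(C)C)[C@H]2C=C(CO[Si](C)(C)C(C)(C)C)[C@@H]1O2 | intermediate
18 | exo-5,6-epoxide of 17 (epoxide oxygen syn to the oxygen bridge) | O=C1[C@H](C/C=C(\C)C(=O)OC(C)(C)C)[C@H]2[C@@H]3O[C@]3(CO[Si](C)(C)C(C)(C)C)[C@@H]1O2 | intermediate
19 | ring-opened β,γ-epoxy ketol: 3,4-epoxy-5-hydroxy-3-(TBSOCH2)cyclohexanone with the 6-side chain, epoxide, 5-OH and side chain all cis | C/C(=C\C[C@H]1C(=O)C[C@@]2(CO[Si](C)(C)C(C)(C)C)O[C@H]2[C@H]1O)C(=O)OC(C)(C)C | intermediate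
20 | tert-butyl (2E)-4-[(1R,5R,6S)-4-{[(TBS)oxy]methyl}-5,6-dihydroxy-2-oxocyclohex-3-en-1-yl]-2-methylbut-2-enoate | C/C(=C\C[C@H]1C(=O)C=C(CO[Si](C)(C)C(C)(C)C)[C@@H](O)[C@H]1O)C(=O)OC(C)(C)C | intermediate
21 | 4,5-O-isopropylidene derivative of 20 (cis-fused acetonide) | C/C(=C\C[C@H]1C(=O)C=C(CO[Si](C)(C)C(C)(C)C)[C@H]2OC(C)(C)O[C@@H]12)C(=O)OC(C)(C)C | intermediate
22 | 2-iodo derivative of 21 | C/C(=C\C[C@H]1C(=O)C(I)=C(CO[Si](C)(C)C(C)(C)C)[C@H]2OC(C)(C)O[C@@H]12)C(=O)OC(C)(C)C | intermediate
23 | (4-bromobut-1-yn-1-yl)trimethylsilane | C[Si](C)(C)C#CCCBr | starting material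
24 | (R)-2-methyloxirane | C[C@@H]1CO1 | starting material
25 | [4-(trimethylsilyl)but-3-yn-1-yl]magnesium bromide | C[Si](C)(C)C#CCC[Mg]Br | intermediate
26 | (2R)-7-(trimethylsilyl)hept-6-yn-2-ol | C[C@@H](O)CCCC#C[Si](C)(C)C | intermediate
27 | (2R)-hept-6-yn-2-ol | C[C@@H](O)CCCC#C | intermediate
28 | (2R,6E)-7-(tributylstannyl)hept-6-en-2-ol | C[C@@H](O)CCC/C=C/[Sn](CCCC)(CCCC)CCCC | intermediate
29 | fully protected target: 2-[(1E,6R)-6-hydroxyhept-1-en-1-yl] derivative of 21 | C/C(=C\C[C@H]1C(=O)C(/C=C/CCC[C@@H](C)O)=C(CO[Si](C)(C)C(C)(C)C)[C@H]2OC(C)(C)O[C@@H]12)C(=O)OC(C)(C)C | intermediate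
30 | pestallic acid I: (2E)-4-[(1R,5R,6S)-5,6-dihydroxy-3-[(1E,6R)-6-hydroxyhept-1-en-1-yl]-4-(hydroxymethyl)-2-oxocyclohex-3-en-1-yl]-2-methylbut-2-enoic acid | C/C(=C\C[C@H]1C(=O)C(/C=C/CCC[C@@H](C)O)=C(CO)[C@@H](O)[C@H]1O)C(=O)O | target

**Total step count:** 18.
**Longest linear sequence:** 12 steps (steps 2, 3, 4, 5, 6, 9, 10, 11, 12, 13, 17, 18).

**Steps most likely to fail**

Step 5. The two diastereomeric enamino esters may co-elute or co-crystallise, or exchange amine on silica, so that the bridgeheads are not resolved. Fallback: set out from 7 and displace the bromide with morpholine to give the racemic morpholine enamino ester F1. Deallylation, decarboxylation and hydrolysis as in step 6 then give the racemic ketone F2. The ketone is resolved by the sulfoximine method: addition of lithiated (S)-N,S-dimethyl-S-phenylsulfoximine (n-BuLi, THF, −78 °C) from the exo face gives two diastereomeric β-hydroxy sulfoximines, which are separated. The one built on the (1S,4S) bicycle, the exo-adduct β-hydroxy sulfoximine F3, is thermolysed in toluene at 110 °C. This releases the enantiopure ketone, and the route is rejoined at 11.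

Step 11. The newly formed γ-oxygenated enone may be reduced further by SmI2, the epoxide may open incompletely, or C6 may epimerise during the base stage. Fallback: set out from 17 and carry out the reductive bridge opening before the oxidation. SmI2 in THF/MeOH at −78 °C, with kinetic α-protonation of the dienolate, gives the β,γ-unsaturated hydroxy ketone F4. Its allylic C5 hydroxyl then directs epoxidation (VO(acac)2 cat., t-BuOOH, CH2Cl2, 0 °C) to the same face, which gives the epoxy ketol 19. Et3N converts 19 into 20 as in the second stage of step 11.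

Step 18. Under the strongly acidic conditions the C5 hydroxyl may be lost by acid-catalysed β-elimination with subsequent aromatisation to a phenol, before the tert-butyl ester is fully cleaved. Fallback: set out from 29 and separate the two tasks. ZnBr2 in CH2Cl2 at rt cleaves the tert-butyl ester selectively and gives the silyl- and acetonide-protected carboxylic acid F5. A sulfonic acid ion-exchange resin in MeOH/H2O at rt then removes the acetonide and the silyl ether under much milder acidity, and the route ends at 30.

**Further compounds**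
F1 | step 5 | racemic prop-2-en-1-yl 5-{[(TBS)oxy]methyl}-3-(morpholin-4-yl)-7-oxabicyclo[2.2.1]hepta-2,5-diene-2-carboxylate | C=CCOC(=O)C1=C(N3CCOCC3)C2OC1C=C2CO[Si](C)(C)C(C)(C)C
F2 | step 5 | racemic 6-{[(TBS)oxy]methyl}-7-oxabicyclo[2.2.1]hept-5-en-2-one | O=C1CC2C=C(CO[Si](C)(C)C(C)(C)C)C1O2
F3 | step 5 | exo-adduct of the (1S,4S) ketone with the lithiated (S)-sulfoximine: 2-endo-hydroxy-2-exo-{[(S)-N-methyl-S-phenylsulfonimidoyl]methyl}-6-{[(TBS)oxy]methyl}-7-oxabicyclo[2.2.1]hept-5-ene | O[C@@]1(C[S@@](=O)(=NC)c3ccccc3)C[C@H]2C=C(CO[Si](C)(C)C(C)(C)C)[C@@H]1O2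
F4 | step 11 | tert-butyl (2E)-4-[(1R,6R)-4-{[(TBS)oxy]methyl}-6-hydroxy-2-oxocyclohex-4-en-1-yl]-2-methylbut-2-enoate (side chain and hydroxyl cis) | C/C(=C\C[C@H]1C(=O)CC(CO[Si](C)(C)C(C)(C)C)=C[C@H]1O)C(=O)OC(C)(C)C
F5 | step 18 | carboxylic acid of 29 (tert-butyl ester cleaved; TBS ether and acetonide intact) | C/C(=C\C[C@H]1C(=O)C(/C=C/CCC[C@@H](C)O)=C(CO[Si](C)(C)C(C)(C)C)[C@H]2OC(C)(C)O[C@@H]12)C(=O)O
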